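## Retrosynthetic overview

1. Numbering: C1 (enone C=O)–C2=C3(Me)–C4–C5–C6(Me)2–C7(O-tiglate)–C8–C9(O-angelate)–C10(Me)–C11, plus bonds C11–C1, C4–C10 and C5–C11. Ring B is the cyclohexene C11–C1–C2–C3–C4–C10, ring A the seven-membered ring C5–C6–C7–C8–C9–C10–C11, and the cyclobutane is C4–C5–C11–C10.
2. Feature the plan rests on: in the cis-fused A/B bicycle, C4–H is allylic (to C2=C3) and γ to C5 along C5–C11–C10–C4, 1,3-diaxial to an axial C5 acyl group on ring B, while C5 is flanked by the hydrogen-free C6. An excited C5 ketone can therefore take that hydrogen and close C4–C5.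
3. Late stage: C9 angelate, C1 enone (from an allylic silyl ether), C7 tiglate and C5–H (from C5–OH) lead back to a tricyclic cyclobutanol. The C4–C5 bond is cut by a Norrish–Yang disconnection to a cis-fused bicyclo[5.4.0]undecenone.
4. Ring B comes from a Diels–Alder reaction (bonds C1–C11 and C4–C10) of a 3-methylcyclohept-2-enone with the silyl dienol ether of 3-methylbut-2-enal. Ring A comes from ring-closing metathesis (C10=C11), with C7 from (S)-pantolactone and C9 from a Shi epoxidation followed by epoxide-to-allylic-alcohol isomerisation.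
5. Order of ring formation: seven-membered ring A, six-membered ring B, then the four-membered ring; the esters are attached last, tiglate before angelate.

Key step: step 15

Assumption: the Diels–Alder adduct is taken as the endo isomer at C1 (O1 cis to the C5 carbonyl); C1 becomes the enone carbonyl in step 21, so its C1 epimer would serve equally.

## Route

Step 1
Reactants: 1 (S)-pantolactone
Product: 2 (S)-3,3-dimethylbutane-1,2,4-triol
Conditions: LiAlH4, THF, 0 °C → reflux; H2O/NaOH work-up
Reagents that add atoms: none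
Why: Hydride reduction of the lactone to the diol does not touch the carbinol stereocentre, which becomes C7.

Step 2
Reactants: 2 (S)-3,3-dimethylbutane-1,2,4-triol
Product: 3 [(2S,4S)-2-(4-methoxyphenyl)-5,5-dimethyl-1,3-dioxan-4-yl]methanol
Conditions: 4-MeOC6H4CH(OMe)2, CSA (cat.), CH2Cl2, rt
Reagents that add atoms: 4-methoxybenzaldehyde dimethyl acetal, COc1ccc(C(OC)OC)cc1
Why: Thermodynamic transacetalisation should give the six-membered arylidene acetal across O5/O7 with the aryl group equatorial and cis to the hydroxymethyl group, leaving only the C8 hydroxyl free.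

Step 3
Reactants: 3 [(2S,4S)-2-(4-methoxyphenyl)-5,5-dimethyl-1,3-dioxan-4-yl]methanol
Product: 5 (2S,4R)-2-(4-methoxyphenyl)-5,5-dimethyl-4-(3-methylbut-2-en-1-yl)-1,3-dioxane, via triflate 4 (not isolated)
Conditions: Tf2O, 2,6-lutidine, CH2Cl2, −78 °C; then Me2C=CHMgBr, CuI (10 mol %), THF, −40 → 0 °C
Reagents that add atoms: 2-methylprop-1-enylmagnesium bromide, CC(C)=C[Mg]Br
Why: Copper-catalysed SN2 coupling of the primary triflate with the alkenyl Grignard reagent forms C8–C9 and brings in the C9=C10 alkene without touching C7.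

Step 4
Reactants: 5 (2S,4R)-2-(4-methoxyphenyl)-5,5-dimethyl-4-(3-methylbut-2-en-1-yl)-1,3-dioxane
Product: 6 (R)-2,2,6-trimethylhept-5-ene-1,3-diol
Conditions: PPTS (cat.), MeOH, rt
Reagents that add atoms: none
Why: Acid-catalysed transacetalisation to methanol releases the 1,3-diol under conditions too mild to hydrate or cyclise the trisubstituted alkene.

Step 5
Reactants: 6 (R)-2,2,6-trimethylhept-5-ene-1,3-diol
Product: 7 (R)-2,2,6-trimethyl-1,3-bis(triethylsilyloxy)hept-5-ene
Conditions: TESOTf, 2,6-lutidine, CH2Cl2, −78 → 0 °C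
Reagents that add atoms: triethylsilyl triflate, CC[Si](CC)(CC)OS(=O)(=O)C(F)(F)F
Why: The silyl triflate silylates both the primary and the hindered neopentyl secondary hydroxyl.

Step 6
Reactants: 7 (R)-2,2,6-trimethyl-1,3-bis(triethylsilyloxy)hept-5-ene
Product: 8 (R)-3-[(R)-3,3-dimethyl-2,4-bis(triethylsilyloxy)butyl]-2,2-dimethyloxirane
Conditions: D-fructose-derived Shi ketone (30 mol %), KHSO5 (as Oxone, 2KHSO5·KHSO4·K2SO4), K2CO3, Bu4NHSO4, MeCN–CH2(OMe)2–aq. Na2B4O7 buffer (pH 10.5), 0 °C
Reagents that add atoms: potassium peroxymonosulfate, [K+].[O-]S(=O)(=O)OO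
Why: Shi asymmetric epoxidation of the trisubstituted alkene through the spiro transition state of the chiral dioxirane should deliver oxygen to the face that gives the (R)-epoxide, which sets C9 under reagent control.

Step 7
Reactants: 8 (R)-3-[(R)-3,3-dimethyl-2,4-bis(triethylsilyloxy)butyl]-2,2-dimethyloxirane
Product: 9 (3R,5R)-2,6,6-trimethyl-5,7-bis(triethylsilyloxy)hept-1-en-3-ol
Conditions: Et2AlCl, LiTMP (from 2,2,6,6-tetramethylpiperidine and n-BuLi), toluene, 0 °C
Reagents that add atoms: none
Why: The aluminium amide removes a proton from a C10 methyl group and opens the tertiary C–O bond of the aluminium-bound epoxide (Yamamoto–Nozaki epoxide-to-allylic-alcohol isomerisation), so the C9–O bond and its configuration are kept.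

Step 8
Reactants: 9 (3R,5R)-2,6,6-trimethyl-5,7-bis(triethylsilyloxy)hept-1-en-3-ol
Product: 10 (3R,5R)-3-(tert-butyldimethylsilyloxy)-2,6,6-trimethyl-5,7-bis(triethylsilyloxy)hept-1-ene
Conditions: TBSOTf, 2,6-lutidine, CH2Cl2, −78 °C
Reagents that add atoms: tert-butyldimethylsilyl triflate, CC(C)(C)[Si](C)(C)OS(=O)(=O)C(F)(F)F
Why: Silylation of the secondary allylic alcohol gives O9 a TBS group and so distinguishes it from O7 (TES).

Step 9
Reactants: 10 (3R,5R)-3-(tert-butyldimethylsilyloxy)-2,6,6-trimethyl-5,7-bis(triethylsilyloxy)hept-1-ene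
Product: 11 (3R,5R)-5-(tert-butyldimethylsilyloxy)-2,2,6-trimethyl-3-(triethylsilyloxy)hept-6-enal
Conditions: (COCl)2, DMSO, CH2Cl2, −78 → −40 °C; then Et3N, −78 °C → rt
Reagents that add atoms: none
Why: Under Swern conditions a primary triethylsilyl ether is cleaved and oxidised to the aldehyde in one operation while secondary TES and TBS ethers survive (selective Swern oxidation of primary TES ethers).

Step 10
Reactants: 11 (3R,5R)-5-(tert-butyldimethylsilyloxy)-2,2,6-trimethyl-3-(triethylsilyloxy)hept-6-enal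
Product: 12 (5R,7R)-7-(tert-butyldimethylsilyloxy)-4,4,8-trimethyl-5-(triethylsilyloxy)nona-1,8-dien-3-ol (both C3 epimers)
Conditions: CH2=CHMgBr, THF, −78 → 0 °C
Reagents that add atoms: vinylmagnesium bromide, C=C[Mg]Br
Why: Grignard addition to the non-enolisable neopentyl aldehyde gives the allylic alcohol, and the configuration of the new carbinol (C5) does not matter because it is oxidised in step 12.

Step 11
Reactants: 12 (5R,7R)-7-(tert-butyldimethylsilyloxy)-4,4,8-trimethyl-5-(triethylsilyloxy)nona-1,8-dien-3-ol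
Product: 13 (4R,6R)-4-(tert-butyldimethylsilyloxy)-3,7,7-trimethyl-6-(triethylsilyloxy)cyclohept-2-en-1-ol (both C1 epimers)
Conditions: second-generation Grubbs catalyst (H2IMes)(PCy3)Cl2Ru=CHPh (5 mol %), CH2Cl2, 40 °C
Reagents that add atoms: none
Why: Ring-closing metathesis should start at the monosubstituted alkene and close on the 1,1-disubstituted one to give the trisubstituted cycloheptene, helped by the gem-dimethyl group.

Step 12
Reactants: 13 (4R,6R)-4-(tert-butyldimethylsilyloxy)-3,7,7-trimethyl-6-(triethylsilyloxy)cyclohept-2-en-1-ol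
Product: 14 (4R,6R)-4-(tert-butyldimethylsilyloxy)-3,7,7-trimethyl-6-(triethylsilyloxy)cyclohept-2-en-1-one
Conditions: Dess–Martin periodinane, NaHCO3, CH2Cl2, 0 °C → rt
Reagents that add atoms: none
Why: Dess–Martin oxidation of the allylic alcohol converges both C5 epimers on the enone, which has no epimerisable centre.

Step 13
Reactants: 15 3-methylbut-2-enal
Product: 16 (E)-tert-butyldimethyl(3-methylbuta-1,3-dienyloxy)silane
Conditions: TBSOTf, Et3N, Et2O, 0 °C → rt
Reagents that add atoms: tert-butyldimethylsilyl triflate, CC(C)(C)[Si](C)(C)OS(=O)(=O)C(F)(F)F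
Why: O-silylation of the enal and γ-deprotonation by Et3N give the 1-silyloxy diene, expected mainly as the E isomer (silyl dienol ether formation).

Step 14
Reactants: 14 (4R,6R)-4-(tert-butyldimethylsilyloxy)-3,7,7-trimethyl-6-(triethylsilyloxy)cyclohept-2-en-1-one; 16 (E)-tert-butyldimethyl(3-methylbuta-1,3-dienyloxy)silane
Product: 17 cis-fused bicyclic C5 ketone (1-OTBS 7-OTES 9-OTBS)
Conditions: Tf2NH (10 mol %), 16 (3 equiv), CH2Cl2, −78 → −40 °C; Et3N quench
Reagents that add atoms: none
Why: In this silyl-triflimide-catalysed Diels–Alder reaction of a silyloxy diene with a β,β-disubstituted cycloalkenone, the unsubstituted diene terminus C4 should bond to the enone β-carbon C10 (the 1-silyloxy and 3-methyl groups direct the same way), the addition is suprafacial (C10 methyl and C11–H cis), it should occur anti to the pseudoaxial C9 silyl ether, and endo orientation puts O1 cis to the C5 carbonyl.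

Step 15
Reactants: 17 cis-fused bicyclic C5 ketone (1-OTBS 7-OTES 9-OTBS)
Product: 18 tricyclic C5 cyclobutanol
Conditions: hν (medium-pressure Hg lamp, Pyrex filter, λ > 300 nm), degassed MeCN (0.005 M), −30 °C
Reagents that add atoms: none
Why: n→π* excitation of the C5 ketone is followed by 1,5-hydrogen transfer from the pseudoaxial allylic C4–H to the carbonyl oxygen through a six-membered transition state, and the 1,4-biradical (C5 ketyl, C2–C3–C4 allyl) recombines at C4 to form the C4–C5 bond. This is a Norrish–Yang photocyclisation, and its closest precedent is the conversion of cyclohexyl ketones carrying an axial acyl group into bicyclo[3.1.1]heptan-6-ols. The cyclobutane C4–C5–C11–C10 is closed by radical–radical coupling of the two ends of the 1,4-biradical (a four-membered closure onto the near terminus of the allyl radical), which turns ring B into a bicyclo[3.1.1]heptene and ring A into a bicyclo[4.1.1]octane. The two new stereocentres are fixed by the rings already present: C5 is tied to C11 directly and to C10 through C6–C9, so the new bond can only form on the face of ring A on which ring B lies, which places C4–H and C6 on the side of the seven-membered bridge and the C5 hydroxyl on the side of the C1–C3 bridge. The step needs hydrogen transfer from C4 only: C4–H is the one allylic γ-C–H bond and lies 1,3-diaxial to the acyl group when C5 is axial on ring B (possible only in the cis-fused bicycle), C2 offers merely a vinylic hydrogen, and the γ-hydrogens on C8, C9 and the C10 methyl are stronger bonds. Closure at C4 and not at the far allyl terminus C2 is expected because ring A restricts rotation about C11–C5 so that the half-filled orbital on C5 faces the carbon that has just given up its hydrogen, β-scission of C10–C11 should be slow because that bond lies near the nodal plane of the allyl π system, and α-cleavage toward the tertiary C6 radical, the real competitor, is largely reversible (C6 carries two identical methyl groups) and is held back by the low temperature.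

Step 16
Reactants: 18 tricyclic C5 cyclobutanol
Product: 19 C5 methyl oxalate of 18
Conditions: ClC(O)CO2Me, DMAP, pyridine, CH2Cl2, 0 °C → rt
Reagents that add atoms: methyl chlorooxoacetate, COC(=O)C(=O)Cl
Why: DMAP-catalysed acylation with the small, very electrophilic oxalyl chloride should esterify the tertiary cyclobutanol without forming its alkoxide, which could fragment back to the ketone by retro-allylation.

Step 17
Reactants: 19 C5 methyl oxalate of 18
Product: 20 C5-deoxy tricycle (1-OTBS 7-OTES 9-OTBS)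
Conditions: Bu3SnH, AIBN, toluene, 100 °C
Reagents that add atoms: none
Why: In this radical deoxygenation of a tertiary methyl oxalate (Dolan–MacMillan variant of the Barton–McCombie reaction) the bridgehead-type C5 radical can accept hydrogen only on its outer face, so C5–H is set by the ring system, and thermal elimination of the oxalate is blocked because every β-hydrogen sits at a bridgehead.

Step 18
Reactants: 20 C5-deoxy tricycle (1-OTBS 7-OTES 9-OTBS)
Product: 21 C7 alcohol (1-OTBS 9-OTBS)
Conditions: PPTS (cat.), MeOH–CH2Cl2 (1:1), 0 °C → rt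
Reagents that add atoms: none
Why: Acid-catalysed methanolysis removes the triethylsilyl ether much faster than the two tert-butyldimethylsilyl ethers, so only O7 is freed.

Step 19
Reactants: 21 C7 alcohol (1-OTBS 9-OTBS); 22 tiglic acid
Product: 24 C7 tiglate (1-OTBS 9-OTBS), via tiglic 2,4,6-trichlorobenzoic anhydride 23 (not isolated)
Conditions: 22, 2,4,6-Cl3C6H2COCl, Et3N, toluene, rt; then 21, DMAP, toluene, 60 °C
Reagents that add atoms: none
Why: Yamaguchi esterification should acylate the hindered neopentyl C7 hydroxyl, and the E alkene of the tiglate is the stable isomer.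

Step 20
Reactants: 24 C7 tiglate (1-OTBS 9-OTBS)
Product: 25 C7 tiglate 1,9-diol
Conditions: HF·pyridine, pyridine, THF, 0 °C → rt
Reagents that add atoms: none
Why: Fluoride cleavage of both TBS ethers under buffered acidic conditions avoids an alkoxide at O9 and hence 1,3-migration of the C7 tiglate.

Step 21
Reactants: 25 C7 tiglate 1,9-diol
Product: 26 9-hydroxy enone (C1 ketone; C7 tiglate)
Conditions: MnO2 (activated, excess), CH2Cl2, rt
Reagents that add atoms: none
Why: MnO2 oxidises only the allylic C1 alcohol (the verbenol-to-verbenone type of oxidation) and leaves the saturated C9 alcohol untouched.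

Step 22
Reactants: 26 9-hydroxy enone (C1 ketone; C7 tiglate); 27 angelic acid
Product: 29 CNP0236543.2 (C9 angelate; C7 tiglate), via angelic 2,4,6-trichlorobenzoic anhydride 28 (not isolated)
Conditions: 27, 2,4,6-Cl3C6H2COCl, Et3N, toluene, rt; then 26, toluene, 80 °C
Reagents that add atoms: none
Why: Acylation by the preformed 2,4,6-trichlorobenzoyl mixed anhydride without a nucleophilic catalyst (Yamaguchi-type angeloylation) should transfer the angeloyl group without Z-to-E isomerisation.

## Compound list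

1 | (S)-pantolactone | CC1(C)COC(=O)[C@H]1O | starting material
2 | (S)-3,3-dimethylbutane-1,2,4-triol | OC[C@@H](O)C(C)(C)CO | intermediate
3 | [(2S,4S)-2-(4-methoxyphenyl)-5,5-dimethyl-1,3-dioxan-4-yl]methanol (cis-2,4) | OC[C@H]1O[C@@H](c2ccc(OC)cc2)OCC1(C)C | intermediate
4 | [(2S,4S)-2-(4-methoxyphenyl)-5,5-dimethyl-1,3-dioxan-4-yl]methyl triflate | O=S(=O)(OC[C@H]1O[C@@H](c2ccc(OC)cc2)OCC1(C)C)C(F)(F)F | intermediate
5 | (2S,4R)-2-(4-methoxyphenyl)-5,5-dimethyl-4-(3-methylbut-2-en-1-yl)-1,3-dioxane | CC(C)=CC[C@H]1O[C@@H](c2ccc(OC)cc2)OCC1(C)C | intermediate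
6 | (R)-2,2,6-trimethylhept-5-ene-1,3-diol | CC(C)=CC[C@@H](O)C(C)(C)CO | intermediate
7 | (R)-2,2,6-trimethyl-1,3-bis(triethylsilyloxy)hept-5-ene | CC(C)=CC[C@@H](O[Si](CC)(CC)CC)C(C)(C)CO[Si](CC)(CC)CC | intermediate
8 | (R)-3-[(R)-3,3-dimethyl-2,4-bis(triethylsilyloxy)butyl]-2,2-dimethyloxirane | CC1(C)O[C@@H]1C[C@@H](O[Si](CC)(CC)CC)C(C)(C)CO[Si](CC)(CC)CC | intermediate
9 | (3R,5R)-2,6,6-trimethyl-5,7-bis(triethylsilyloxy)hept-1-en-3-ol | C=C(C)[C@H](O)C[C@@H](O[Si](CC)(CC)CC)C(C)(C)CO[Si](CC)(CC)CC | intermediate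
10 | (3R,5R)-3-(tert-butyldimethylsilyloxy)-2,6,6-trimethyl-5,7-bis(triethylsilyloxy)hept-1-ene | C=C(C)[C@H](O[Si](C)(C)C(C)(C)C)C[C@@H](O[Si](CC)(CC)CC)C(C)(C)CO[Si](CC)(CC)CC | intermediate
11 | (3R,5R)-5-(tert-butyldimethylsilyloxy)-2,2,6-trimethyl-3-(triethylsilyloxy)hept-6-enal | C=C(C)[C@H](O[Si](C)(C)C(C)(C)C)C[C@@H](O[Si](CC)(CC)CC)C(C)(C)C=O | intermediate
12 | (5R,7R)-7-(tert-butyldimethylsilyloxy)-4,4,8-trimethyl-5-(triethylsilyloxy)nona-1,8-dien-3-ol, both C3 epimers | C=CC(O)C(C)(C)[C@H](O[Si](CC)(CC)CC)C[C@@H](O[Si](C)(C)C(C)(C)C)C(C)=C | intermediate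
13 | (4R,6R)-4-(tert-butyldimethylsilyloxy)-3,7,7-trimethyl-6-(triethylsilyloxy)cyclohept-2-en-1-ol, both C1 epimers | CC1=CC(O)C(C)(C)[C@H](O[Si](CC)(CC)CC)C[C@H]1O[Si](C)(C)C(C)(C)C | intermediate
14 | (4R,6R)-4-(tert-butyldimethylsilyloxy)-3,7,7-trimethyl-6-(triethylsilyloxy)cyclohept-2-en-1-one | CC1=CC(=O)C(C)(C)[C@H](O[Si](CC)(CC)CC)C[C@H]1O[Si](C)(C)C(C)(C)C | intermediate
15 | 3-methylbut-2-enal | CC(C)=CC=O | starting material
16 | (E)-tert-butyldimethyl(3-methylbuta-1,3-dienyloxy)silane | C=C(C)/C=C/O[Si](C)(C)C(C)(C)C | intermediate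
17 | cis-fused bicyclo[5.4.0]undec-2-ene C5 ketone: 1-OTBS, 7-OTES, 9-OTBS, 3,6,6,10-tetramethyl; C10–Me and C11–H cis, O9 cis to the C10 methyl, O7 trans to O9, O1 cis to C5 | CC(C)(C)[Si](C)(C)O[C@@H]1C[C@@H](O[Si](CC)(CC)CC)C(C)(C)C(=O)[C@H]2[C@@H](O[Si](C)(C)C(C)(C)C)C=C(C)C[C@]21C | intermediate
18 | tricyclic C5 cyclobutanol (C4–C5 closed; C5–OH on the side of the C1–C3 bridge; silyl ethers as in 17) | CC(C)(C)[Si](C)(C)O[C@@H]1C[C@@H](O[Si](CC)(CC)CC)C(C)(C)[C@]2(O)[C@H]3[C@@H](O[Si](C)(C)C(C)(C)C)C=C(C)[C@@H]2[C@]31C | intermediate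
19 | C5 methyl oxalate of 18 | CC(C)(C)[Si](C)(C)O[C@@H]1C[C@@H](O[Si](CC)(CC)CC)C(C)(C)[C@]2(OC(=O)C(=O)OC)[C@H]3[C@@H](O[Si](C)(C)C(C)(C)C)C=C(C)[C@@H]2[C@]31C | intermediate
20 | C5-deoxy tricycle (C5–H; 1-OTBS, 7-OTES, 9-OTBS) | CC(C)(C)[Si](C)(C)O[C@@H]1C[C@@H](O[Si](CC)(CC)CC)C(C)(C)[C@@H]2[C@H]3[C@@H](O[Si](C)(C)C(C)(C)C)C=C(C)[C@@H]2[C@]31C | intermediate
21 | C7 alcohol (1-OTBS, 9-OTBS) | CC(C)(C)[Si](C)(C)O[C@@H]1C[C@@H](O)C(C)(C)[C@@H]2[C@H]3[C@@H](O[Si](C)(C)C(C)(C)C)C=C(C)[C@@H]2[C@]31C | intermediate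
22 | tiglic acid | C/C=C(\C)C(=O)O | starting material
23 | tiglic 2,4,6-trichlorobenzoic anhydride | C/C=C(\C)C(=O)OC(=O)c1c(Cl)cc(Cl)cc1Cl | intermediate
24 | C7 tiglate (1-OTBS, 9-OTBS) | CC(C)(C)[Si](C)(C)O[C@@H]1C[C@@H](OC(=O)/C(C)=C/C)C(C)(C)[C@@H]2[C@H]3[C@@H](O[Si](C)(C)C(C)(C)C)C=C(C)[C@@H]2[C@]31C | intermediate
25 | C7 tiglate 1,9-diol | O[C@@H]1C[C@@H](OC(=O)/C(C)=C/C)C(C)(C)[C@@H]2[C@H]3[C@@H](O)C=C(C)[C@@H]2[C@]31C | intermediate
26 | 9-hydroxy enone (C1 ketone, C7 tiglate) | O[C@@H]1C[C@@H](OC(=O)/C(C)=C/C)C(C)(C)[C@@H]2[C@H]3C(=O)C=C(C)[C@@H]2[C@]31C | intermediate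
27 | angelic acid | C/C=C(/C)C(=O)O | starting material
28 | angelic 2,4,6-trichlorobenzoic anhydride | C/C=C(/C)C(=O)OC(=O)c1c(Cl)cc(Cl)cc1Cl | intermediate
29 | CNP0236543.2 (C9 angelate, C7 tiglate, C1 enone) | C/C=C(/C)C(=O)O[C@@H]1C[C@@H](OC(=O)/C(C)=C/C)C(C)(C)[C@@H]2[C@H]3C(=O)C=C(C)[C@@H]2[C@]31C | target

## Step count and risks

Total step count: 22. Longest linear sequence: 21 steps (steps 1–12 and 14–22); step 13 is a one-step side branch that makes the diene.

Steps most likely to fail:

**Step 15 (photocyclisation).** What may go wrong: α-cleavage of the excited ketone at C5–C6 outruns transfer of the C4 hydrogen, or the bulky silyl ether next to the acyl group (cis at C1/C11) keeps C5 out of the axial position on ring B, or the β-silyloxy ketone loses silanol. The fallback addresses the last two; α-cleavage can only be moderated by temperature. It sets out from 14 and comes back at 26: the cyclobutane is closed on a ketone without the C1 oxygen, and C1 is oxidised at the end. Enone 14 and isoprene under Lewis-acid catalysis (EtAlCl2, CH2Cl2, −30 °C → rt; para orientation, anti to O9) should give the cis-fused C1-unsubstituted ketone F1. Irradiation as in step 15 gives the cyclobutanol F2. Methyl chlorooxoacetate/DMAP gives the oxalate F3, and Bu3SnH/AIBN gives the deoxygenated tricycle F4. PPTS/MeOH frees the C7 alcohol F5, and Yamaguchi acylation with anhydride 23 gives the tiglate F6. Allylic oxidation of the ring CH2 at C1 (CrO3, 3,5-dimethylpyrazole, CH2Cl2, −20 °C; the α-pinene-to-verbenone pattern) gives the C9-silylated enone F7, and HF·pyridine then gives 26.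

**Step 14 (Diels–Alder).** What may go wrong: the acid-labile silyl dienol ether is consumed by desilylation or by open-chain conjugate addition before the congested C10–C4 bond and the ring are formed, or the acid catalyst strips the triethylsilyl ether.

**Step 17 (radical deoxygenation).** What may go wrong: at 100 °C the strained C5 cyclobutyl radical opens by β-scission of C4–C10 (toward a conjugated diene) before it meets the stannane, or the hindered oxalate fragments slowly. The fallback sets out from 18 and comes back at 20, replacing the tin hydride chain by electron transfer at room temperature. The lithium alkoxide of 18 (LiN(SiMe3)2, THF, −78 °C) and 4-MeC6H4COCl give the C5 p-toluate F8. SmI2/HMPA in THF at rt fragments its radical anion, and the C5 radical is reduced at once to the organosamarium and protonated to 20.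

## Further compounds

F1 | step 15 | cis-fused C1-unsubstituted bicyclic C5 ketone (isoprene adduct of 14; 7-OTES, 9-OTBS) | CC(C)(C)[Si](C)(C)O[C@@H]1C[C@@H](O[Si](CC)(CC)CC)C(C)(C)C(=O)[C@H]2CC=C(C)C[C@]21C
F2 | step 15 | C1-unsubstituted tricyclic C5 cyclobutanol | CC(C)(C)[Si](C)(C)O[C@@H]1C[C@@H](O[Si](CC)(CC)CC)C(C)(C)[C@]2(O)[C@H]3CC=C(C)[C@@H]2[C@]31C
F3 | step 15 | C5 methyl oxalate of F2 | CC(C)(C)[Si](C)(C)O[C@@H]1C[C@@H](O[Si](CC)(CC)CC)C(C)(C)[C@]2(OC(=O)C(=O)OC)[C@H]3CC=C(C)[C@@H]2[C@]31C
F4 | step 15 | C1-unsubstituted C5-deoxy tricycle (7-OTES, 9-OTBS) | CC(C)(C)[Si](C)(C)O[C@@H]1C[C@@H](O[Si](CC)(CC)CC)C(C)(C)[C@@H]2[C@H]3CC=C(C)[C@@H]2[C@]31C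
F5 | step 15 | C1-unsubstituted C7 alcohol (9-OTBS) | CC(C)(C)[Si](C)(C)O[C@@H]1C[C@@H](O)C(C)(C)[C@@H]2[C@H]3CC=C(C)[C@@H]2[C@]31C
F6 | step 15 | C1-unsubstituted C7 tiglate (9-OTBS) | CC(C)(C)[Si](C)(C)O[C@@H]1C[C@@H](OC(=O)/C(C)=C/C)C(C)(C)[C@@H]2[C@H]3CC=C(C)[C@@H]2[C@]31C
F7 | step 15 | C9-silylated enone (C1 ketone, C7 tiglate, 9-OTBS) | CC(C)(C)[Si](C)(C)O[C@@H]1C[C@@H](OC(=O)/C(C)=C/C)C(C)(C)[C@@H]2[C@H]3C(=O)C=C(C)[C@@H]2[C@]31C
F8 | step 17 | C5 p-toluate of 18 | CC(C)(C)[Si](C)(C)O[C@@H]1C[C@@H](O[Si](CC)(CC)CC)C(C)(C)[C@]2(OC(=O)c4ccc(C)cc4)[C@H]3[C@@H](O[Si](C)(C)C(C)(C)C)C=C(C)[C@@H]2[C@]31C
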